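## Structural features

The target is made of four guaiacyl C6–C3 units. A tetrahydrofuran (O1, C2–C5) carries ring B at C2, a hydroxymethyl group at C3 and the 4-hydroxy-3-methoxybenzyl group (ring A) at C4. Ring B is also the benzo ring of dihydrobenzofuran B, whose C2 carries ring C; ring C is the benzo ring of dihydrobenzofuran C, whose C2 carries the 4-hydroxy-3-methoxyphenyl ring D. The seven stereocenters fall into three separate groups: C2/C3/C4 of the tetrahydrofuran (2R,3R,4R), C2/C3 of dihydrobenzofuran B (2R,3S) and C2/C3 of dihydrobenzofuran C (2S,3R). In the tetrahydrofuran all three substituents sit on one face, so the C2 aryl group is cis to the C3 hydroxymethyl group; this is the less stable arrangement and cannot be reached by equilibration through a benzylic cation. Both dihydrobenzofurans are trans but of opposite absolute sense, so each needs its own stereochemical control. The fragile sites are the three O–CH(aryl) carbons, each para to a ring oxygen and therefore open to acid ionization and to hydrogenolysis, together with two free phenols on electron-rich rings and three primary alcohols. The real difficulty is to grow dihydrobenzofuran B on a finished C unit with independent absolute control and then to build the all-cis tetrahydrofuran without acid. The key step uses the fact that in dihydrobenzofuran B the chain C2–C3–CH2O is a coniferyl unit with C2 on the ring B phenol oxygen O1 and C3 on the ortho carbon C3a: an ortho-iodophenol and a cinnamyl unit supply every atom, and the radical step forms C3–C3a and the CH2–O bond.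

## Logic of the disconnections

**39 ⇒ 38 ⇒ 37.** The O–H bonds of the two phenols and three primary alcohols are traded for O–benzyl and O–silyl bonds. The reason is that the hydride, boron, titanium and palladium steps need a molecule without acidic protons. No skeletal simplification results, but each group leaves under its own neutral conditions. The demand is that hydrogenolysis removes two aryl benzyl ethers faster than it opens three cyclic benzylic ethers.

**37 ⇒ 34 + 35.** The bond between the exocyclic CH2 on C4 and ring A is cut, together with the C4–H bond. This brings ring A in last and turns the C4 stereocenter into a planar exocyclic alkene. One stereocenter and one aryl ring are removed. The forward hydroboration must come from the face opposite the two cis substituents, and the alkylborane must couple with an electron-rich aryl bromide.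

**34 ⇒ 33 ⇒ 32.** The exocyclic C=C is traced to a C=O, and the O1–C5 bond of the tetrahydrofuran is cut as a carbenoid O–H insertion. The closure is neutral and does not involve the benzylic carbinol carbon, so an open-chain syn pair becomes the ring cis pair. The ring is reduced to an acyclic hydroxy diazoketone. The demand is that the stereocenter next to the ketone in 33 is not epimerized during closure and methylenation.

**32 ⇒ 29 ⇒ 27 ⇒ 21 + 25; 25 ⇒ 22 + 23.** The C2–C3 bond of the tetrahydrofuran is cut as an aldol bond. An auxiliary-controlled syn-aldol sets both centers in an absolute sense that does not depend on the four remote stereocenters. The problem is reduced to an aryl aldehyde and a three-carbon acyl unit. The demand is a Z-enolate of a β-silyloxy acyl unit that does not eliminate, and conversion of the imide into a diazoketone without loss of the β-hydroxyl.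

**21 ⇒ 20 ⇒ 19 ⇒ 18 ⇒ 17.** No skeletal bond is cut; the formyl group is traced to the methyl ester and the silyl ethers to the aminoxy ethers. The ester is the robust form of this carbon for the radical step and for N–O cleavage. The demand is one reductive step that cleaves both N–O bonds.

**17 ⇒ 16 + 9 (key).** The C3–C3a bond and the CH2–O bond of dihydrobenzofuran B are cut. This removes a ring, a stereocenter and the oxygen function in one operation and leaves an aryl iodide with a branched allyl ether. In 16 the ring C oxygen is still the aminoxy ether from the first cyclization, so no protecting-group exchange lies between the two cyclizations. The demand is that closure beats capture of the aryl radical, capture beats hydrogen transfer to the primary radical, and the closure is trans-selective.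

**16 ⇒ 14 + 12; 14 ⇒ 13.** The O1–C2 bond of dihydrobenzofuran B (allylic C–O) is cut. This separates ring B as a simple iodophenol and puts the C2 configuration under catalyst control. The demand is branched-selective, enantioselective attack by a phenoxide that is substituted at both ortho positions and carries a para ester.

**12 ⇒ 11 ⇒ 10 ⇒ 8 + 9; 8 ⇒ 6 + 4.** The same two cuts are applied to dihydrobenzofuran C (C3–C3a and CH2–O, then O1–C2), followed by adjustment of the side chain from acrylate to allylic carbonate. Using the mirror-image ligand gives the opposite absolute sense. Two achiral aromatic building blocks remain. The demand is that the acrylate stays out of the radical chemistry.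

**6 ⇒ 5; 4 ⇒ 3 ⇒ 2 ⇒ 1.** The acrylate C=C of 6 is cut as a Wittig bond. The carbonate C–O of 4 is traced to the alcohol, and the alcohol to an ester of 1. Both ends are cheap commercial materials. The only demand is E geometry, which a stabilized ylide and the natural acid provide.

## Other disconnections considered

**Alternative 1:** The cut is again the C3–C3a bond of a dihydrobenzofuran (here the C–D unit), traced to a 1,2-aryl shift. The retron is flavanone A2, in which the future C3 is the ring methylene next to the C4 carbonyl and C2 already carries ring D. Forward, PhI(OAc)2 and H2SO4 in HC(OMe)3 would form the C3–C4 enol ether and attach iodine at C3. The fused benzo ring then moves from C4 to C3 as iodobenzene leaves; the six-membered ring contracts and C4 ends as the methyl ester of A1.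
- In favour: C2 would be set earlier by an asymmetric ring closure and is not touched by the shift. The trans relationship is thermodynamic because C3 is epimerizable next to the ester; this is better than the chosen plan, where the ratio is fixed kinetically. No tin is used, which is also better. The C3 carbon arrives as an ester that a hydride turns into CH2OH.
- Against: the medium is a strong acid and an oxidant, so ring D must be detuned as a sulfonate (the tosyloxy group of A1) and re-protected later. A flavanone can lose its C2 configuration by reversible ring opening under acid. Migration of the C2 aryl group competes when that group is electron-rich. The second use, for dihydrobenzofuran B, would need a flavanone whose C2 aryl group is the whole C unit, with a para oxygen that cannot be detuned and a benzylic ether that acid can open.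
- Structure: equal; both plans form C3–C3a and place the oxygenated carbon on C3.
- Mechanism: the radical addition is neutral and indifferent to electron-rich arenes and benzylic ethers; the cationic shift is not.
- Step economy: the alternative needs condensation, asymmetric closure, contraction, ester reduction, protecting-group exchange and conversion of the bromide of A1 for each ring, against two steps per ring in the chosen plan.

**Alternative 2:** The cut is the C2–C3 bond of the tetrahydrofuran. The retron is the cis-fused furofuranone A3, whose lactone holds C3 (as the α-carbon), C4 and ring A through a sacrificial benzylic C–O bond. Its precursor is the α-diazo lactone A4, which carries the B–C unit as a benzyl-type ether. Forward, Rh2(OAc)4 would generate the carbenoid at the lactone α-carbon; it inserts into the benzylic ether C–H bond next to ring B and closes the tetrahydrofuran. Later the lactone carbonyl is reduced to the C3 hydroxymethyl group and the lactone benzylic C–O bond is hydrogenolysed to give the C4 benzyl group.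
- In favour: the cis ring fusion gives the C3/C4 cis relationship and the endo position of ring B gives the C2/C3 cis relationship in the same event. Ring B enters by simple O-alkylation. For the tetrahydrofuran alone this is shorter than the aldol, O–H insertion, methylenation and hydroboration–coupling sequence, and on that point it is the better plan.
- Against: it does not address dihydrobenzofurans B and C, so it could replace only the endgame, not the key step. The carbenoid must choose one benzylic C–H bond and the endo transition state among other α-oxy C–H bonds and electron-rich arenes. A4 needs a trans-disubstituted lactone of defined absolute configuration and a base-mediated diazo transfer. The closing hydrogenolysis must cleave one benzylic C–O bond and spare three others.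
- Structure: A3 holds all three tetrahydrofuran centers in one bicycle; the chosen plan sets them in two separate, individually predictable steps.
- Mechanism: both use a dirhodium carbenoid, but O–H insertion is the more dependable reaction.
- Step economy: better by about three steps for the tetrahydrofuran, equal for the rest.

**Alternative 3:** The cut is the O1–C2 bond of dihydrobenzofuran B. The retron is the phenolic carbinol A6: C3 already carries ring B with its free ortho hydroxyl and the benzyloxymethyl group, and C2 is a secondary alcohol next to ring C, as either epimer. Forward, catalytic BF3·OEt2 at low temperature would ionize the carbinol to a cation stabilized by the para oxygen of ring C. The phenol oxygen closes the ring from the side away from the C3 substituent to give A5.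
- In favour: the step is stereoconvergent, so both carbinol epimers funnel into the trans product. On this point it is better than the chosen plan, where C2 must be set by a catalyst and the trans ratio is kinetic. It uses no tin. The bromide of A5 becomes a formyl group in one step, against two from the ester.
- Against: the stereocenter that matters, C3, is a benzylic methine that must be made beforehand in the right absolute sense and independently of the C unit. In practice this means an auxiliary-controlled C–C bond formation, reduction, protection and phenol release for each dihydrobenzofuran. The Lewis acid also meets the benzylic ether of the finished C unit, which can open and offer its cation to an electron-rich ring.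
- Structure: equal in convergence; the alternative forms C–O last, the chosen plan C–C last.
- Mechanism: the cation route depends on the same electron-richness that makes the molecule acid-sensitive; the radical route does not.
- Step economy: five to six steps and a stoichiometric auxiliary per ring, against two steps per ring.

Key step: step 11

**Assumptions and abbreviations**

- Assumption on the chemistry: the (Ra,R,R) enantiomer of ligand L is taken to give the (R) branched aryl ether from an (E)-3-arylallyl carbonate, by analogy with cinnamyl carbonates. If the sense is the reverse, the ligand enantiomers of steps 5 and 10 are exchanged and nothing else changes.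
- Assumption on supply: 22, 23 and 35 are taken as catalogue compounds.
- L = O,O′-(1,1′-binaphthalene-2,2′-diyl) N,N-bis(1-phenylethyl)phosphoramidite.
- TMPO = (2,2,6,6-tetramethylpiperidin-1-yl)oxy; TBSO = tert-butyldimethylsilyloxy.
- U = (2S,3R)-2-[4-(benzyloxy)-3-methoxyphenyl]-7-methoxy-3-(TMPO-methyl)-2,3-dihydro-1-benzofuran-5-yl.
- Q = (2R,3S)-2-{(2S,3R)-2-[4-(benzyloxy)-3-methoxyphenyl]-3-(TBSO-methyl)-7-methoxy-2,3-dihydro-1-benzofuran-5-yl}-3-(TBSO-methyl)-7-methoxy-2,3-dihydro-1-benzofuran-5-yl.

## Steps

Step 1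
Reactants: 1 ferulic acid
Product: 2 benzyl (E)-3-[4-(benzyloxy)-3-methoxyphenyl]prop-2-enoate
Conditions: BnBr (2.2 equiv), K2CO3, DMF, 60 °C
Reagents that add atoms: benzyl bromide, BrCc1ccccc1
Why: Williamson-type alkylation; K2CO3 deprotonates both the acid and the phenol and each displaces bromide, which masks the ring D phenol for the whole route and turns the acid into a reducible ester.

Step 2
Reactants: 2 benzyl (E)-3-[4-(benzyloxy)-3-methoxyphenyl]prop-2-enoate
Product: 3 (E)-3-[4-(benzyloxy)-3-methoxyphenyl]prop-2-en-1-ol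
Conditions: i-Bu2AlH (DIBAL-H), CH2Cl2, −78 → 0 °C; aq. KNaC4H4O6
Reagents that add atoms: none
Why: 1,2-Reduction of a conjugated ester by an aluminium hydride should give the allylic alcohol and leave the alkene and the aryl benzyl ether alone; the benzyl alcohol released is removed on the column.

Step 3
Reactants: 3 (E)-3-[4-(benzyloxy)-3-methoxyphenyl]prop-2-en-1-ol
Product: 4 (E)-3-[4-(benzyloxy)-3-methoxyphenyl]prop-2-en-1-yl methyl carbonate
Conditions: ClCO2Me, pyridine, CH2Cl2, 0 °C
Reagents that add atoms: methyl chloroformate, COC(=O)Cl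
Why: O-Acylation with a chloroformate installs the leaving group needed for allyl–iridium formation; pyridine takes up HCl so the p-alkoxycinnamyl system never meets acid.

Step 4
Reactants: 5 5-iodovanillin
Product: 6 methyl (E)-3-(4-hydroxy-3-iodo-5-methoxyphenyl)prop-2-enoate
Conditions: Ph3P=CHCO2Me, toluene, 90 °C
Reagents that add atoms: methyl (triphenylphosphoranylidene)acetate, COC(=O)C=P(c1ccccc1)(c1ccccc1)c1ccccc1
Why: Wittig olefination with a stabilized ylide should give the E acrylate directly on the free phenol; the iodine ortho to the hydroxyl is the future radical site of ring C.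

Step 5
Reactants: 6 methyl (E)-3-(4-hydroxy-3-iodo-5-methoxyphenyl)prop-2-enoate; 4 (E)-3-[4-(benzyloxy)-3-methoxyphenyl]prop-2-en-1-yl methyl carbonate
Product: 8 methyl (E)-3-[4-({(1S)-1-[4-(benzyloxy)-3-methoxyphenyl]prop-2-en-1-yl}oxy)-3-iodo-5-methoxyphenyl]prop-2-enoate, via sodium aryloxide 7 (not isolated)
Conditions: NaH, THF, 0 °C; then [Ir(cod)Cl]2 (2 mol%), (Sa,S,S)-L (4 mol%, pre-activated with n-PrNH2), 4, THF, rt → 40 °C
Reagents that add atoms: sodium hydride, [Na+].[H-] (sodium kept only in 7)
Why: Iridium-catalysed allylic etherification; the cyclometalated Ir–phosphoramidite forms a π-allyl complex from 4 and the aryloxide attacks the aryl-bearing terminus, so the branched ether forms with the ligand fixing the (S) configuration of the future C2 of dihydrobenzofuran C. Both ortho positions of the phenol are occupied, so an aromatic Claisen rearrangement has no outlet.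

Step 6
Reactants: 8 methyl (E)-3-[4-({(1S)-1-[4-(benzyloxy)-3-methoxyphenyl]prop-2-en-1-yl}oxy)-3-iodo-5-methoxyphenyl]prop-2-enoate; 9 TEMPO
Product: 10 methyl (E)-3-(U)prop-2-enoate
Conditions: TEMPO (6 equiv), Bu3SnH (3 equiv, syringe pump), degassed toluene, 70 °C
Reagents that add atoms: none
Why: Aryl radical 5-exo-trig cyclization with nitroxide capture, the same reaction type as the key step; the stannyl radical takes the iodine, the aryl radical closes onto the vinyl group trans to the C2 aryl group (pseudo-equatorial in the transition state) and TEMPO captures the primary radical. Intramolecular closure should outrun any addition to the acrylate.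

Step 7
Reactants: 10 methyl (E)-3-(U)prop-2-enoate
Product: 11 (E)-3-(U)prop-2-en-1-ol
Conditions: i-Bu2AlH (DIBAL-H), CH2Cl2, −78 °C; aq. KNaC4H4O6
Reagents that add atoms: none
Why: 1,2-Reduction of the conjugated ester; the hindered aminoxy ether is inert to hydride and is kept as the protecting group of the ring C hydroxymethyl group, which saves a cleavage and a silylation at this stage.

Step 8
Reactants: 11 (E)-3-(U)prop-2-en-1-ol
Product: 12 (E)-3-(U)prop-2-en-1-yl methyl carbonate
Conditions: ClCO2Me, pyridine, CH2Cl2, 0 °C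
Reagents that add atoms: methyl chloroformate, COC(=O)Cl
Why: Carbonate formation as in step 3; the basic medium protects the acid-labile benzylic ether and the electron-rich cinnamyl system.

Step 9
Reactants: 13 methyl vanillate
Product: 14 methyl 4-hydroxy-3-iodo-5-methoxybenzoate
Conditions: NIS, TsOH·H2O (cat.), MeCN, rt
Reagents that add atoms: N-iodosuccinimide, O=C1CCC(=O)N1I
Why: Electrophilic aromatic iodination; the hydroxyl directs iodine to the only free ortho position because the para position holds the ester.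

Step 10
Reactants: 14 methyl 4-hydroxy-3-iodo-5-methoxybenzoate; 12 (E)-3-(U)prop-2-en-1-yl methyl carbonate
Product: 16 methyl 3-iodo-5-methoxy-4-{[(1R)-1-(U)prop-2-en-1-yl]oxy}benzoate, via sodium aryloxide 15 (not isolated)
Conditions: NaH, THF, 0 °C; then [Ir(cod)Cl]2 (2 mol%), (Ra,R,R)-L (4 mol%, pre-activated with n-PrNH2), 12, THF, rt → 40 °C
Reagents that add atoms: sodium hydride, [Na+].[H-] (sodium kept only in 15)
Why: The same iridium-catalysed allylic etherification with the mirror-image ligand, so the new C–O carbon should be (R) whatever the remote ring C centers are (catalyst control). The iodo and methoxy groups flanking the ether oxygen block a Claisen rearrangement, and the product carries the iodide and the vinyl group in the 1,5 relationship needed for ring closure.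

Step 11
Reactants: 16 methyl 3-iodo-5-methoxy-4-{[(1R)-1-(U)prop-2-en-1-yl]oxy}benzoate; 9 TEMPO
Product: 17 methyl (2R,3S)-7-methoxy-3-(TMPO-methyl)-2-(U)-2,3-dihydro-1-benzofuran-5-carboxylate
Conditions: TEMPO (6 equiv), Bu3SnH (3 equiv, syringe pump over several hours), degassed toluene, 70 °C
Reagents that add atoms: none
Why: TEMPO takes hydrogen from Bu3SnH, and the stannyl radical abstracts iodine from ring B of 16, the weakest bond in the molecule, to give a σ-aryl radical. This radical adds to the internal vinyl carbon in a 5-exo-trig closure, forming C3–C3a and dihydrobenzofuran B, and the exocyclic primary radical couples with TEMPO to form the CH2–O bond. The closest known reaction type is the tin-hydride-mediated cyclization of ortho-halophenyl allyl ethers with nitroxide capture. The new stereocenter C3 is set by the existing C2 center: in the chair-like transition state the ring C aryl group is pseudo-equatorial and the alkene terminus turns away from it, so the trans (2R,3S) ring should result. The step needs closure before capture of the aryl radical, which the much higher rate of the intramolecular addition secures. It also needs capture before hydrogen transfer to the primary radical, which slow addition of the stannane and excess nitroxide secure; the short oxygen-containing tether enforces exo closure, and ring expansion by aryl migration is too slow to compete. No chain operates, since each turnover uses one stannane and two nitroxides, so no azo initiator is added. Ester, benzyl ether, the benzylic ether of the C unit and the aminoxy ether already present do not react with these radicals.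

Step 12
Reactants: 17 methyl (2R,3S)-7-methoxy-3-(TMPO-methyl)-2-(U)-2,3-dihydro-1-benzofuran-5-carboxylate
Product: 18 methyl (2R,3S)-2-{(2S,3R)-2-[4-(benzyloxy)-3-methoxyphenyl]-3-(hydroxymethyl)-7-methoxy-2,3-dihydro-1-benzofuran-5-yl}-3-(hydroxymethyl)-7-methoxy-2,3-dihydro-1-benzofuran-5-carboxylate
Conditions: Zn dust, AcOH/THF/H2O (3:1:1), 60 °C
Reagents that add atoms: none
Why: Dissolving-metal reduction of N–O bonds; zinc in acetic acid should cleave both aminoxy ethers in one operation, while the ester, the benzyl ether and the cyclic benzylic ethers tolerate warm acetic acid.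

Step 13
Reactants: 18 methyl (2R,3S)-2-{(2S,3R)-2-[4-(benzyloxy)-3-methoxyphenyl]-3-(hydroxymethyl)-7-methoxy-2,3-dihydro-1-benzofuran-5-yl}-3-(hydroxymethyl)-7-methoxy-2,3-dihydro-1-benzofuran-5-carboxylate
Product: 19 methyl ester Q–CO2CH3
Conditions: TBSCl, imidazole, DMF, rt
Reagents that add atoms: tert-butyldimethylsilyl chloride, CC(C)(C)[Si](C)(C)Cl
Why: Imidazole-promoted silylation of both primary alcohols; the silyl ethers withstand the hydride, boron, rhodium, titanium and palladium steps and leave at the end with fluoride, without acid.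

Step 14
Reactants: 19 methyl ester Q–CO2CH3
Product: 20 benzylic alcohol Q–CH2OH
Conditions: i-Bu2AlH (DIBAL-H), CH2Cl2, −78 → 0 °C; aq. KNaC4H4O6
Reagents that add atoms: none
Why: Full hydride reduction of the aryl ester; going to the alcohol and back is preferred to a partial reduction because neither step can stop short or overshoot.

Step 15
Reactants: 20 benzylic alcohol Q–CH2OH
Product: 21 aldehyde Q–CHO
Conditions: MnO2, CH2Cl2, rt
Reagents that add atoms: none
Why: MnO2 oxidizes benzylic alcohols under neutral conditions and stops at the aldehyde; silyl, benzyl and benzylic ethers are not affected.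

Step 16
Reactants: 22 3-(tert-butyldimethylsilyloxy)propanoic acid; 23 (R)-4-benzyl-1,3-oxazolidin-2-one
Product: 25 (R)-4-benzyl-3-[3-(tert-butyldimethylsilyloxy)propanoyl]-1,3-oxazolidin-2-one, via mixed pivalic anhydride 24 (not isolated)
Conditions: PivCl, Et3N, THF, −20 °C; then 23, LiCl, rt
Reagents that add atoms: pivaloyl chloride, CC(C)(C)C(=O)Cl (atoms kept only in 24)
Why: N-Acylation of the oxazolidinone through a mixed anhydride with LiCl/Et3N activation; no strong base is present, so the β-silyloxy acyl unit should not eliminate.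

Step 17
Reactants: 21 aldehyde Q–CHO; 25 (R)-4-benzyl-3-[3-(tert-butyldimethylsilyloxy)propanoyl]-1,3-oxazolidin-2-one
Product: 27 (R)-4-benzyl-3-[(2R,3R)-2-(TBSO-methyl)-3-hydroxy-3-(Q)propanoyl]-1,3-oxazolidin-2-one, via Z dibutylboron enolate 26 (not isolated)
Conditions: Bu2BOTf, i-Pr2NEt, CH2Cl2, 0 °C; 21, −78 → 0 °C; pH 7 buffer, MeOH, H2O2, 0 °C
Reagents that add atoms: dibutylboron triflate, CCCCB(CCCC)OS(=O)(=O)C(F)(F)F (atoms kept only in 26)
Why: Evans syn-aldol; the Z boron enolate adds to the aldehyde through a closed chair transition state on the enolate face away from the auxiliary benzyl group. This should set (2R,3R), the future C3 and C2 of the tetrahydrofuran, in the syn relationship that becomes cis in the ring. The auxiliary overrides the remote stereocenters of Q.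

Step 18
Reactants: 27 (R)-4-benzyl-3-[(2R,3R)-2-(TBSO-methyl)-3-hydroxy-3-(Q)propanoyl]-1,3-oxazolidin-2-one
Product: 29 (2R,3R)-2-(TBSO-methyl)-3-hydroxy-3-(Q)propanoic acid, via peroxy acid 28 (not isolated)
Conditions: LiOH, H2O2, THF/H2O, 0 °C; aq. Na2SO3; dilute HCl to pH 4
Reagents that add atoms: hydrogen peroxide, OO
Why: Hydroperoxide anion attacks the exocyclic imide carbonyl selectively and the peracid is reduced by sulfite; at 0 °C retro-aldol cleavage should not compete, and the auxiliary is recovered.

Step 19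
Reactants: 29 (2R,3R)-2-(TBSO-methyl)-3-hydroxy-3-(Q)propanoic acid
Product: 32 (3R,4R)-3-(TBSO-methyl)-1-diazo-4-hydroxy-4-(Q)butan-2-one, via mixed carbonic anhydride 30 (not isolated), via silyl diazoketone 31 (not isolated)
Conditions: i-BuOCOCl (1.0 equiv), N-methylmorpholine, THF, −20 °C; then Me3SiCHN2, MeCN, 0 °C → rt; aqueous work-up
Reagents that add atoms: isobutyl chloroformate, CC(C)COC(=O)Cl (atoms kept only in 30); trimethylsilyldiazomethane, C[Si](C)(C)C=[N+]=[N-]
Why: Diazoketone synthesis of the Arndt–Eistert type; the carboxylate reacts with one equivalent of chloroformate much faster than the secondary alcohol, the mixed anhydride acylates the diazo carbon, and the C-silyl group is lost on work-up.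

Step 20
Reactants: 32 (3R,4R)-3-(TBSO-methyl)-1-diazo-4-hydroxy-4-(Q)butan-2-one
Product: 33 (4R,5R)-4-(TBSO-methyl)-5-(Q)dihydrofuran-3(2H)-one
Conditions: Rh2(OAc)4 (2 mol%), CH2Cl2, rt, slow addition of 32
Reagents that add atoms: none
Why: Intramolecular O–H insertion of a rhodium carbenoid; the hydroxyl captures the carbenoid and the five-membered ring closes under neutral conditions. The carbinol carbon is not a reaction site, so the syn pair becomes the cis pair.

Step 21
Reactants: 33 (4R,5R)-4-(TBSO-methyl)-5-(Q)dihydrofuran-3(2H)-one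
Product: 34 tert-butyldimethyl{[(2R,3R)-4-methylidene-2-(Q)oxolan-3-yl]methoxy}silane
Conditions: Cp2TiMe2, toluene, 65 °C, dark
Reagents that add atoms: dimethyltitanocene, C[Ti](C)(C1C=CC=C1)C1C=CC=C1
Why: Petasis methylenation; Cp2Ti=CH2 formed on heating adds to the carbonyl and the oxatitanacycle collapses to the alkene. The reagent is not basic, so the stereocenter next to the ketone and the β-silyloxy group should survive where a phosphorus ylide could epimerize or eliminate.

Step 22
Reactants: 34 tert-butyldimethyl{[(2R,3R)-4-methylidene-2-(Q)oxolan-3-yl]methoxy}silane; 35 1-(benzyloxy)-4-bromo-2-methoxybenzene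
Product: 37 (2R,3R,4R)-4-[4-(benzyloxy)-3-methoxybenzyl]-3-(TBSO-methyl)-2-(Q)oxolane, via B-alkyl borane 36 (not isolated)
Conditions: 9-BBN-H, THF, rt → 50 °C; then 35, Pd(dppf)Cl2 (5 mol%), aq. K3PO4, DMF, 50 °C
Reagents that add atoms: 9-borabicyclo[3.3.1]nonane, [H]B1C2CCCC1CCC2 (atoms other than hydrogen kept only in 36)
Why: Hydroboration followed by B-alkyl Suzuki–Miyaura coupling; 9-BBN-H adds to the exocyclic alkene from the face opposite the two cis substituents with boron on the terminal carbon, so the new C4–H is trans to them and the center should be (4R), all-cis. The alkylborane then transmetalates to the arylpalladium species from 35 and reductive elimination forms the benzylic C–C bond.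

Step 23
Reactants: 37 (2R,3R,4R)-4-[4-(benzyloxy)-3-methoxybenzyl]-3-(TBSO-methyl)-2-(Q)oxolane
Product: 38 (2R,3R,4R)-4-[4-(benzyloxy)-3-methoxybenzyl]-3-(hydroxymethyl)-2-{(2R,3S)-2-[(2S,3R)-2-[4-(benzyloxy)-3-methoxyphenyl]-3-(hydroxymethyl)-7-methoxy-2,3-dihydro-1-benzofuran-5-yl]-3-(hydroxymethyl)-7-methoxy-2,3-dihydro-1-benzofuran-5-yl}oxolane
Conditions: Bu4NF, THF, 0 °C → rt
Reagents that add atoms: none
Why: Fluoride cleaves the three primary silyl ethers; the medium is close to neutral, so the benzylic ethers and all stereocenters are not at risk.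

Step 24
Reactants: 38 (2R,3R,4R)-4-[4-(benzyloxy)-3-methoxybenzyl]-3-(hydroxymethyl)-2-{(2R,3S)-2-[(2S,3R)-2-[4-(benzyloxy)-3-methoxyphenyl]-3-(hydroxymethyl)-7-methoxy-2,3-dihydro-1-benzofuran-5-yl]-3-(hydroxymethyl)-7-methoxy-2,3-dihydro-1-benzofuran-5-yl}oxolane
Product: 39 target CNP0395728.1
Conditions: H2 (1 atm), Pd/C, EtOAc/MeOH, rt, stopped when 38 is consumed
Reagents that add atoms: none
Why: Hydrogenolysis of the two aryl benzyl ethers; these should cleave much faster than the cyclic benzylic C–O bonds of the tetrahydrofuran and the dihydrobenzofurans, and filtration leaves the polyphenol without reagent residues.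

## Compound list

1 | ferulic acid, (E)-3-(4-hydroxy-3-methoxyphenyl)prop-2-enoic acid | COc1cc(/C=C/C(=O)O)ccc1O | starting material
2 | benzyl (E)-3-[4-(benzyloxy)-3-methoxyphenyl]prop-2-enoate | COc1cc(/C=C/C(=O)OCc2ccccc2)ccc1OCc1ccccc1 | intermediate
3 | (E)-3-[4-(benzyloxy)-3-methoxyphenyl]prop-2-en-1-ol | COc1cc(/C=C/CO)ccc1OCc1ccccc1 | intermediate
4 | (E)-3-[4-(benzyloxy)-3-methoxyphenyl]prop-2-en-1-yl methyl carbonate | COC(=O)OC/C=C/c1ccc(OCc2ccccc2)c(OC)c1 | intermediate
5 | 5-iodovanillin, 4-hydroxy-3-iodo-5-methoxybenzaldehyde | COc1cc(C=O)cc(I)c1O | starting material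
6 | methyl (E)-3-(4-hydroxy-3-iodo-5-methoxyphenyl)prop-2-enoate | COC(=O)/C=C/c1cc(OC)c(O)c(I)c1 | intermediate
7 | sodium 2-iodo-6-methoxy-4-[(E)-3-methoxy-3-oxoprop-1-en-1-yl]phenoxide | COC(=O)/C=C/c1cc(OC)c([O-])c(I)c1.[Na+] | intermediate (not isolated)
8 | methyl (E)-3-[4-({(1S)-1-[4-(benzyloxy)-3-methoxyphenyl]prop-2-en-1-yl}oxy)-3-iodo-5-methoxyphenyl]prop-2-enoate | COC(=O)/C=C/c1cc(OC)c(O[C@@H](C=C)c2ccc(OCc3ccccc3)c(OC)c2)c(I)c1 | intermediate
9 | TEMPO, 2,2,6,6-tetramethylpiperidine-1-oxyl | CC1(C)CCCC(C)(C)N1[O] | starting material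
10 | methyl (E)-3-[(2S,3R)-2-[4-(benzyloxy)-3-methoxyphenyl]-7-methoxy-3-(TMPO-methyl)-2,3-dihydro-1-benzofuran-5-yl]prop-2-enoate | COC(=O)/C=C/c1cc(OC)c2c(c1)[C@H](CON3C(C)(C)CCCC3(C)C)[C@@H](c3ccc(OCc4ccccc4)c(OC)c3)O2 | intermediate
11 | (E)-3-[(2S,3R)-2-[4-(benzyloxy)-3-methoxyphenyl]-7-methoxy-3-(TMPO-methyl)-2,3-dihydro-1-benzofuran-5-yl]prop-2-en-1-ol | OC/C=C/c1cc(OC)c2c(c1)[C@H](CON3C(C)(C)CCCC3(C)C)[C@@H](c3ccc(OCc4ccccc4)c(OC)c3)O2 | intermediate
12 | (E)-3-[(2S,3R)-2-[4-(benzyloxy)-3-methoxyphenyl]-7-methoxy-3-(TMPO-methyl)-2,3-dihydro-1-benzofuran-5-yl]prop-2-en-1-yl methyl carbonate | COC(=O)OC/C=C/c1cc(OC)c2c(c1)[C@H](CON3C(C)(C)CCCC3(C)C)[C@@H](c3ccc(OCc4ccccc4)c(OC)c3)O2 | intermediate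
13 | methyl vanillate, methyl 4-hydroxy-3-methoxybenzoate | COC(=O)c1ccc(O)c(OC)c1 | starting material
14 | methyl 4-hydroxy-3-iodo-5-methoxybenzoate | COC(=O)c1cc(OC)c(O)c(I)c1 | intermediate
15 | sodium 2-iodo-6-methoxy-4-(methoxycarbonyl)phenoxide | COC(=O)c1cc(OC)c([O-])c(I)c1.[Na+] | intermediate (not isolated)
16 | methyl 3-iodo-5-methoxy-4-{[(1R)-1-(U)prop-2-en-1-yl]oxy}benzoate | COC(=O)c1cc(OC)c(O[C@H](C=C)c3cc(OC)c5c(c3)[C@H](CON7C(C)(C)CCCC7(C)C)[C@@H](c3ccc(OCc6ccccc6)c(OC)c3)O5)c(I)c1 | intermediate
17 | methyl (2R,3S)-7-methoxy-3-(TMPO-methyl)-2-(U)-2,3-dihydro-1-benzofuran-5-carboxylate | COC(=O)c1cc(OC)c2c(c1)[C@@H](CON7C(C)(C)CCCC7(C)C)[C@H](c3cc(OC)c5c(c3)[C@H](CON8C(C)(C)CCCC8(C)C)[C@@H](c3ccc(OCc6ccccc6)c(OC)c3)O5)O2 | intermediate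
18 | methyl (2R,3S)-2-{(2S,3R)-2-[4-(benzyloxy)-3-methoxyphenyl]-3-(hydroxymethyl)-7-methoxy-2,3-dihydro-1-benzofuran-5-yl}-3-(hydroxymethyl)-7-methoxy-2,3-dihydro-1-benzofuran-5-carboxylate | COC(=O)c1cc(OC)c2c(c1)[C@@H](CO)[C@H](c3cc(OC)c5c(c3)[C@H](CO)[C@@H](c3ccc(OCc6ccccc6)c(OC)c3)O5)O2 | intermediate
19 | methyl ester Q–CO2CH3 | COC(=O)c1cc(OC)c2c(c1)[C@@H](CO[Si](C)(C)C(C)(C)C)[C@H](c3cc(OC)c5c(c3)[C@H](CO[Si](C)(C)C(C)(C)C)[C@@H](c3ccc(OCc6ccccc6)c(OC)c3)O5)O2 | intermediate
20 | benzylic alcohol Q–CH2OH | OCc1cc(OC)c2c(c1)[C@@H](CO[Si](C)(C)C(C)(C)C)[C@H](c3cc(OC)c5c(c3)[C@H](CO[Si](C)(C)C(C)(C)C)[C@@H](c3ccc(OCc6ccccc6)c(OC)c3)O5)O2 | intermediate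
21 | aldehyde Q–CHO | O=Cc1cc(OC)c2c(c1)[C@@H](CO[Si](C)(C)C(C)(C)C)[C@H](c3cc(OC)c5c(c3)[C@H](CO[Si](C)(C)C(C)(C)C)[C@@H](c3ccc(OCc6ccccc6)c(OC)c3)O5)O2 | intermediate
22 | 3-(tert-butyldimethylsilyloxy)propanoic acid | CC(C)(C)[Si](C)(C)OCCC(=O)O | starting material
23 | (R)-4-benzyl-1,3-oxazolidin-2-one | O=C1N[C@H](Cc2ccccc2)CO1 | starting material
24 | 3-(tert-butyldimethylsilyloxy)propanoic pivalic anhydride | CC(C)(C)[Si](C)(C)OCCC(=O)OC(=O)C(C)(C)C | intermediate (not isolated)
25 | (R)-4-benzyl-3-[3-(tert-butyldimethylsilyloxy)propanoyl]-1,3-oxazolidin-2-one | CC(C)(C)[Si](C)(C)OCCC(=O)N1C(=O)OC[C@H]1Cc1ccccc1 | intermediate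
26 | Z dibutylboron enolate of 25 | CCCCB(CCCC)O/C(=C\CO[Si](C)(C)C(C)(C)C)N1C(=O)OC[C@H]1Cc1ccccc1 | intermediate (not isolated)
27 | (R)-4-benzyl-3-[(2R,3R)-2-(TBSO-methyl)-3-hydroxy-3-(Q)propanoyl]-1,3-oxazolidin-2-one | O[C@@H](c3cc(OC)c4c(c3)[C@@H](CO[Si](C)(C)C(C)(C)C)[C@H](c3cc(OC)c5c(c3)[C@H](CO[Si](C)(C)C(C)(C)C)[C@@H](c3ccc(OCc6ccccc6)c(OC)c3)O5)O4)[C@@H](CO[Si](C)(C)C(C)(C)C)C(=O)N1C(=O)OC[C@H]1Cc1ccccc1 | intermediate
28 | (2R,3R)-2-(TBSO-methyl)-3-hydroxy-3-(Q)propaneperoxoic acid | O[C@@H](c3cc(OC)c4c(c3)[C@@H](CO[Si](C)(C)C(C)(C)C)[C@H](c3cc(OC)c5c(c3)[C@H](CO[Si](C)(C)C(C)(C)C)[C@@H](c3ccc(OCc6ccccc6)c(OC)c3)O5)O4)[C@@H](CO[Si](C)(C)C(C)(C)C)C(=O)OO | intermediate (not isolated)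
29 | (2R,3R)-2-(TBSO-methyl)-3-hydroxy-3-(Q)propanoic acid | O[C@@H](c3cc(OC)c4c(c3)[C@@H](CO[Si](C)(C)C(C)(C)C)[C@H](c3cc(OC)c5c(c3)[C@H](CO[Si](C)(C)C(C)(C)C)[C@@H](c3ccc(OCc6ccccc6)c(OC)c3)O5)O4)[C@@H](CO[Si](C)(C)C(C)(C)C)C(=O)O | intermediate
30 | mixed anhydride of 29 with isobutyl hydrogen carbonate | O[C@@H](c3cc(OC)c4c(c3)[C@@H](CO[Si](C)(C)C(C)(C)C)[C@H](c3cc(OC)c5c(c3)[C@H](CO[Si](C)(C)C(C)(C)C)[C@@H](c3ccc(OCc6ccccc6)c(OC)c3)O5)O4)[C@@H](CO[Si](C)(C)C(C)(C)C)C(=O)OC(=O)OCC(C)C | intermediate (not isolated)
31 | (3R,4R)-3-(TBSO-methyl)-1-diazo-4-hydroxy-4-(Q)-1-(trimethylsilyl)butan-2-one | O[C@@H](c3cc(OC)c4c(c3)[C@@H](CO[Si](C)(C)C(C)(C)C)[C@H](c3cc(OC)c5c(c3)[C@H](CO[Si](C)(C)C(C)(C)C)[C@@H](c3ccc(OCc6ccccc6)c(OC)c3)O5)O4)[C@@H](CO[Si](C)(C)C(C)(C)C)C(=O)C(=[N+]=[N-])[Si](C)(C)C | intermediate (not isolated)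
32 | (3R,4R)-3-(TBSO-methyl)-1-diazo-4-hydroxy-4-(Q)butan-2-one | O[C@@H](c3cc(OC)c4c(c3)[C@@H](CO[Si](C)(C)C(C)(C)C)[C@H](c3cc(OC)c5c(c3)[C@H](CO[Si](C)(C)C(C)(C)C)[C@@H](c3ccc(OCc6ccccc6)c(OC)c3)O5)O4)[C@@H](CO[Si](C)(C)C(C)(C)C)C(=O)C=[N+]=[N-] | intermediate
33 | (4R,5R)-4-(TBSO-methyl)-5-(Q)dihydrofuran-3(2H)-one | O=C1CO[C@@H](c3cc(OC)c4c(c3)[C@@H](CO[Si](C)(C)C(C)(C)C)[C@H](c3cc(OC)c5c(c3)[C@H](CO[Si](C)(C)C(C)(C)C)[C@@H](c3ccc(OCc6ccccc6)c(OC)c3)O5)O4)[C@H]1CO[Si](C)(C)C(C)(C)C | intermediate
34 | tert-butyldimethyl{[(2R,3R)-4-methylidene-2-(Q)oxolan-3-yl]methoxy}silane | C=C1CO[C@@H](c3cc(OC)c4c(c3)[C@@H](CO[Si](C)(C)C(C)(C)C)[C@H](c3cc(OC)c5c(c3)[C@H](CO[Si](C)(C)C(C)(C)C)[C@@H](c3ccc(OCc6ccccc6)c(OC)c3)O5)O4)[C@H]1CO[Si](C)(C)C(C)(C)C | intermediate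
35 | 1-(benzyloxy)-4-bromo-2-methoxybenzene | COc1cc(Br)ccc1OCc1ccccc1 | starting material
36 | 9-{[(3R,4R,5R)-4-(TBSO-methyl)-5-(Q)oxolan-3-yl]methyl}-9-borabicyclo[3.3.1]nonane | C(B1C2CCCC1CCC2)[C@H]1CO[C@@H](c3cc(OC)c4c(c3)[C@@H](CO[Si](C)(C)C(C)(C)C)[C@H](c3cc(OC)c5c(c3)[C@H](CO[Si](C)(C)C(C)(C)C)[C@@H](c3ccc(OCc6ccccc6)c(OC)c3)O5)O4)[C@H]1CO[Si](C)(C)C(C)(C)C | intermediate (not isolated)
37 | (2R,3R,4R)-4-[4-(benzyloxy)-3-methoxybenzyl]-3-(TBSO-methyl)-2-(Q)oxolane | COc1cc(C[C@H]2CO[C@@H](c3cc(OC)c4c(c3)[C@@H](CO[Si](C)(C)C(C)(C)C)[C@H](c3cc(OC)c5c(c3)[C@H](CO[Si](C)(C)C(C)(C)C)[C@@H](c3ccc(OCc6ccccc6)c(OC)c3)O5)O4)[C@H]2CO[Si](C)(C)C(C)(C)C)ccc1OCc1ccccc1 | intermediate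
38 | (2R,3R,4R)-4-[4-(benzyloxy)-3-methoxybenzyl]-3-(hydroxymethyl)-2-{(2R,3S)-2-[(2S,3R)-2-[4-(benzyloxy)-3-methoxyphenyl]-3-(hydroxymethyl)-7-methoxy-2,3-dihydro-1-benzofuran-5-yl]-3-(hydroxymethyl)-7-methoxy-2,3-dihydro-1-benzofuran-5-yl}oxolane | COc1cc(C[C@H]2CO[C@@H](c3cc(OC)c4c(c3)[C@@H](CO)[C@H](c3cc(OC)c5c(c3)[C@H](CO)[C@@H](c3ccc(OCc6ccccc6)c(OC)c3)O5)O4)[C@H]2CO)ccc1OCc1ccccc1 | intermediate
39 | CNP0395728.1, (2R,3R,4R)-4-(4-hydroxy-3-methoxybenzyl)-3-(hydroxymethyl)-2-{(2R,3S)-3-(hydroxymethyl)-2-[(2S,3R)-3-(hydroxymethyl)-2-(4-hydroxy-3-methoxyphenyl)-7-methoxy-2,3-dihydro-1-benzofuran-5-yl]-7-methoxy-2,3-dihydro-1-benzofuran-5-yl}oxolane | COc1cc(C[C@H]2CO[C@@H](c3cc(OC)c4c(c3)[C@@H](CO)[C@H](c3cc(OC)c5c(c3)[C@H](CO)[C@@H](c3ccc(O)c(OC)c3)O5)O4)[C@H]2CO)ccc1O | target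

## Step count and least certain steps

Total: 24 steps. Longest linear sequence: 21 steps, from 1 to 39 through steps 1–3, 5–8, 10–15 and 17–24. Steps 4, 9 and 16 are branch steps.

**Step 11 (key).** The likely failures are hydrogen transfer to the cyclized primary radical before the nitroxide captures it, and incomplete trans selectivity. The first arises because capture is bimolecular and competes with reduction by the stannane or by the hydroxylamine that builds up. The second arises because the preference rests only on a pseudo-equatorial aryl group. Fallback, from 16: the same 5-exo closure is run as a chain oxygenation. Bu3SnH is added slowly to 16 in toluene under a stream of dry air, so that dioxygen captures the primary radical and the peroxyl radical carries the chain; the hydroperoxide is reduced in the same flask with PPh3. This gives methyl (2R,3S)-3-(hydroxymethyl)-7-methoxy-2-(U)-2,3-dihydro-1-benzofuran-5-carboxylate F2, whose ring C oxygen is still the aminoxy ether. The zinc and acetic acid treatment of step 12 then takes F2 to 18. A minor cis isomer would be removed at 17 or 18, where the two are diastereomers.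

**Step 10.** The likely failure is loss of branched selectivity and of configuration at the new ether carbon. The aryloxide 15 is substituted at both ortho positions and is weakly nucleophilic, and the product is the ether of an acidic phenol at a para-oxygenated benzylic, allylic carbon that the catalyst can ionize again. Step 5 is the same reaction on cheap material and would be optimized first. Fallback, from 12 and 14: [Cp*Ru(MeCN)3]PF6 (catalytic) with K2CO3 in acetone gives the branched ether without control of the new center. The product is 16 together with its epimer at the ether carbon, methyl 3-iodo-5-methoxy-4-{[(1S)-1-(U)prop-2-en-1-yl]oxy}benzoate F1. Because the C unit is already a single enantiomer the two are diastereomers; they are separated by chromatography and 16 rejoins the route at step 11.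

**Step 19.** The likely failure is acylation of the free β-hydroxyl by the chloroformate, or closure of the mixed anhydride to a β-lactone that loses CO2, since the alcohol is only two carbons from the activated carboxyl. Fallback, from 27: Et3SiOTf and 2,6-lutidine give the triethylsilyl ether of 27 F3. LiOH/H2O2 gives the O-triethylsilyl acid F4. Its mixed anhydride with i-BuOCOCl is treated with Me3SiCHN2 to give the O-triethylsilyl diazoketone F5. HF·pyridine buffered with pyridine at 0 °C removes the secondary triethylsilyl group in the presence of the primary TBS ethers and returns 32.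

**Step 21.** The likely failure is epimerization at the carbon next to the ketone, or β-elimination of the ring oxygen or the silyloxy group, during a slow methylenation of a hindered ketone at 65 °C. Fallback, from 33: Me3SiCH2MgCl with CeCl3 in THF at −78 °C adds to the carbonyl without enolization and gives the tertiary β-hydroxysilane (4R,5R)-4-(TBSO-methyl)-5-(Q)-3-[(trimethylsilyl)methyl]oxolan-3-ol F6. KH in THF at 0 °C then effects the Peterson elimination and returns 34.

**Step 22.** The likely failure is slow transmetalation of a β-branched alkylborane to the arylpalladium species from an electron-rich bromide, with protodeboronation or β-hydride elimination taking over. Facial selectivity of the hydroboration is the lesser risk because both ring substituents shield the same face. Fallback, from 34: the borane 36 is formed as before and oxidized with NaBO3·4H2O to the all-cis alcohol [(3S,4R,5R)-4-(TBSO-methyl)-5-(Q)oxolan-3-yl]methanol F7. I2, PPh3 and imidazole convert it into the iodide (2R,3R,4R)-4-(iodomethyl)-3-(TBSO-methyl)-2-(Q)oxolane F8. Zn dust with LiCl in THF gives the alkylzinc iodide F9. Negishi coupling of F9 with 35 (Pd(OAc)2, SPhos, THF, rt → 50 °C) returns 37.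

## Further compounds

F1 | step 10 | methyl 3-iodo-5-methoxy-4-{[(1S)-1-(U)prop-2-en-1-yl]oxy}benzoate (epimer of 16 at the ether carbon) | COC(=O)c1cc(OC)c(O[C@@H](C=C)c3cc(OC)c5c(c3)[C@H](CON7C(C)(C)CCCC7(C)C)[C@@H](c3ccc(OCc6ccccc6)c(OC)c3)O5)c(I)c1
F2 | step 11 | methyl (2R,3S)-3-(hydroxymethyl)-7-methoxy-2-(U)-2,3-dihydro-1-benzofuran-5-carboxylate | COC(=O)c1cc(OC)c2c(c1)[C@@H](CO)[C@H](c3cc(OC)c5c(c3)[C@H](CON7C(C)(C)CCCC7(C)C)[C@@H](c3ccc(OCc6ccccc6)c(OC)c3)O5)O2
F3 | step 19 | (R)-4-benzyl-3-[(2R,3R)-2-(TBSO-methyl)-3-(Q)-3-(triethylsilyloxy)propanoyl]-1,3-oxazolidin-2-one | CC[Si](CC)(CC)O[C@@H](c3cc(OC)c4c(c3)[C@@H](CO[Si](C)(C)C(C)(C)C)[C@H](c3cc(OC)c5c(c3)[C@H](CO[Si](C)(C)C(C)(C)C)[C@@H](c3ccc(OCc6ccccc6)c(OC)c3)O5)O4)[C@@H](CO[Si](C)(C)C(C)(C)C)C(=O)N1C(=O)OC[C@H]1Cc1ccccc1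
F4 | step 19 | (2R,3R)-2-(TBSO-methyl)-3-(Q)-3-(triethylsilyloxy)propanoic acid | CC[Si](CC)(CC)O[C@@H](c3cc(OC)c4c(c3)[C@@H](CO[Si](C)(C)C(C)(C)C)[C@H](c3cc(OC)c5c(c3)[C@H](CO[Si](C)(C)C(C)(C)C)[C@@H](c3ccc(OCc6ccccc6)c(OC)c3)O5)O4)[C@@H](CO[Si](C)(C)C(C)(C)C)C(=O)O
F5 | step 19 | (3R,4R)-3-(TBSO-methyl)-1-diazo-4-(Q)-4-(triethylsilyloxy)butan-2-one | CC[Si](CC)(CC)O[C@@H](c3cc(OC)c4c(c3)[C@@H](CO[Si](C)(C)C(C)(C)C)[C@H](c3cc(OC)c5c(c3)[C@H](CO[Si](C)(C)C(C)(C)C)[C@@H](c3ccc(OCc6ccccc6)c(OC)c3)O5)O4)[C@@H](CO[Si](C)(C)C(C)(C)C)C(=O)C=[N+]=[N-]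
F6 | step 21 | (4R,5R)-4-(TBSO-methyl)-5-(Q)-3-[(trimethylsilyl)methyl]oxolan-3-ol (C3 configuration not defined) | C[Si](C)(C)CC1(O)CO[C@@H](c3cc(OC)c4c(c3)[C@@H](CO[Si](C)(C)C(C)(C)C)[C@H](c3cc(OC)c5c(c3)[C@H](CO[Si](C)(C)C(C)(C)C)[C@@H](c3ccc(OCc6ccccc6)c(OC)c3)O5)O4)[C@H]1CO[Si](C)(C)C(C)(C)C
F7 | step 22 | [(3S,4R,5R)-4-(TBSO-methyl)-5-(Q)oxolan-3-yl]methanol (all-cis) | OC[C@H]1CO[C@@H](c3cc(OC)c4c(c3)[C@@H](CO[Si](C)(C)C(C)(C)C)[C@H](c3cc(OC)c5c(c3)[C@H](CO[Si](C)(C)C(C)(C)C)[C@@H](c3ccc(OCc6ccccc6)c(OC)c3)O5)O4)[C@H]1CO[Si](C)(C)C(C)(C)C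
F8 | step 22 | (2R,3R,4R)-4-(iodomethyl)-3-(TBSO-methyl)-2-(Q)oxolane | IC[C@H]1CO[C@@H](c3cc(OC)c4c(c3)[C@@H](CO[Si](C)(C)C(C)(C)C)[C@H](c3cc(OC)c5c(c3)[C@H](CO[Si](C)(C)C(C)(C)C)[C@@H](c3ccc(OCc6ccccc6)c(OC)c3)O5)O4)[C@H]1CO[Si](C)(C)C(C)(C)C
F9 | step 22 | {[(3R,4R,5R)-4-(TBSO-methyl)-5-(Q)oxolan-3-yl]methyl}zinc iodide | I[Zn]C[C@H]1CO[C@@H](c3cc(OC)c4c(c3)[C@@H](CO[Si](C)(C)C(C)(C)C)[C@H](c3cc(OC)c5c(c3)[C@H](CO[Si](C)(C)C(C)(C)C)[C@@H](c3ccc(OCc6ccccc6)c(OC)c3)O5)O4)[C@H]1CO[Si](C)(C)C(C)(C)C
A1 | alternative 1 | methyl (2S,3S)-5-bromo-7-methoxy-2-[3-methoxy-4-(tosyloxy)phenyl]-2,3-dihydro-1-benzofuran-3-carboxylate (trans) | Brc1cc(OC)c2c(c1)[C@H](C(=O)OC)[C@@H](c3ccc(OS(=O)(=O)c4ccc(C)cc4)c(OC)c3)O2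
A2 | alternative 1 | (2S)-6-bromo-8-methoxy-2-[3-methoxy-4-(tosyloxy)phenyl]chroman-4-one | O=C1C[C@@H](c2ccc(OS(=O)(=O)c3ccc(C)cc3)c(OC)c2)Oc2c(OC)cc(Br)cc12
A3 | alternative 2 | cis-fused furofuranone with ring B (as Q) endo and ring A (as its benzyl ether) exo | COc1cc([C@@H]7[C@H]2CO[C@@H](c3cc(OC)c4c(c3)[C@@H](CO[Si](C)(C)C(C)(C)C)[C@H](c3cc(OC)c5c(c3)[C@H](CO[Si](C)(C)C(C)(C)C)[C@@H](c3ccc(OCc6ccccc6)c(OC)c3)O5)O4)[C@H]2C(=O)O7)ccc1OCc1ccccc1
A4 | alternative 2 | 5-[4-(benzyloxy)-3-methoxyphenyl]-3-diazo-4-{[(Q)methoxy]methyl}dihydrofuran-2(3H)-one | COc1cc([C@@H]7[C@@H](COCc3cc(OC)c4c(c3)[C@@H](CO[Si](C)(C)C(C)(C)C)[C@H](c3cc(OC)c5c(c3)[C@H](CO[Si](C)(C)C(C)(C)C)[C@@H](c3ccc(OCc6ccccc6)c(OC)c3)O5)O4)C(=[N+]=[N-])C(=O)O7)ccc1OCc1ccccc1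
A5 | alternative 3 | benzyl-protected bis-dihydrobenzofuran aryl bromide (ring B 2R,3S; ring C 2S,3R) | Brc1cc(OC)c2c(c1)[C@@H](COCc7ccccc7)[C@H](c3cc(OC)c5c(c3)[C@H](COCc4ccccc4)[C@@H](c3ccc(OCc6ccccc6)c(OC)c3)O5)O2
A6 | alternative 3 | 2-[3-(benzyloxy)-1-hydroxy-1-(benzyl-protected C unit)propan-2-yl]-4-bromo-6-methoxyphenol, either carbinol epimer | Brc1cc(OC)c(O)c(c1)[C@@H](COCc7ccccc7)C(O)c3cc(OC)c5c(c3)[C@H](COCc4ccccc4)[C@@H](c3ccc(OCc6ccccc6)c(OC)c3)O5
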